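**Plan**
Retrosynthesis: the two benzyl–O bonds at O5 and O8 are cut last. The C4 ketone is traced back to a (4S) carbinol, and the racemic pyranone ring is cut at O1–C2 and C2–C3 (hexadecanal plus a 2-hydroxyacetophenone). The aryl–acetyl bond is cut next, and the aryl–O1 bond goes back to the formyl carbon of 2,5-dihydroxybenzaldehyde.
Forward: benzylation, Baeyer–Villiger oxidation to the phenol, MOM ether, ortho-lithiation and acetylation, MOM removal. Pyrrolidine condensation with hexadecanal then joins the chain and closes the one new ring (the pyranone) as a racemate.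
Stereochemistry: C2 is fixed in step 7, where the racemic ketone is reduced with RuCl(p-cymene)[(S,S)-TsDPEN] under racemising conditions. The extra C4 centre is removed by reoxidation, and hydrogenolysis frees the phenols without base.
Enabling feature: C2 is β to the C4 carbonyl and carries the aryl oxygen O1. Base therefore opens and recloses the O1–C2 bond of the pyranone ring through the 2-hydroxyaryl enone, which keeps both ketone enantiomers in equilibrium until C4 is reduced.

Key step: step 7

Remark: O5 and O8 travel as benzyl ethers so that the final unmasking is a neutral hydrogenolysis that cannot open the base-labile O1–C2 bond; the (2R,4S) outcome with the (S,S) ligand is assigned by analogy with aryl alkyl ketones.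

Step 1
Reactants: 1 2,5-dihydroxybenzaldehyde
Product: 2 2,5-bis(benzyloxy)benzaldehyde
Conditions: BnBr (2.4 equiv), K2CO3 (3 equiv), DMF, 60 °C, N2
Reagents that add atoms: benzyl bromide, BrCc1ccccc1
Why: Williamson etherification of both phenoxides by SN2 displacement of bromide should go to completion in warm DMF, the hydrogen-bonded 2-OH reacting more slowly than the 5-OH.

Step 2
Reactants: 2 2,5-bis(benzyloxy)benzaldehyde
Product: 4 2,5-bis(benzyloxy)phenol, via 2,5-bis(benzyloxy)phenyl formate 3 (not isolated)
Conditions: mCPBA, CH2Cl2, 0 °C to rt; aq. NaHCO3 wash; crude formate, K2CO3 (cat.), MeOH, rt, N2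
Reagents that add atoms: 3-chloroperoxybenzoic acid (mCPBA), O=C(OO)c1cccc(Cl)c1
Why: Baeyer–Villiger oxidation of an electron-rich benzaldehyde (Dakin-type) proceeds with migration of the alkoxy-substituted aryl group to give the aryl formate, which mild methanolysis cleaves to the phenol without touching the benzyl ethers.

Step 3
Reactants: 4 2,5-bis(benzyloxy)phenol
Product: 5 1,4-bis(benzyloxy)-2-(methoxymethoxy)benzene
Conditions: NaH, THF, 0 °C; MOMCl, 0 °C to rt
Reagents that add atoms: chloromethyl methyl ether (MOMCl), COCCl
Why: Williamson-type O-alkylation of the sodium phenoxide with the reactive chloromethyl ether installs the MOM group, which later directs lithiation and can be removed in the presence of benzyl ethers.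

Step 4
Reactants: 5 1,4-bis(benzyloxy)-2-(methoxymethoxy)benzene
Product: 8 1-[3,6-bis(benzyloxy)-2-(methoxymethoxy)phenyl]ethan-1-one, via aryllithium 6 (not isolated), via lithium hemiaminal 7 (not isolated)
Conditions: n-BuLi, TMEDA, THF, −20 °C; MeC(O)N(OMe)Me, −78 to 0 °C; sat. aq. NH4Cl
Reagents that add atoms: N-methoxy-N-methylacetamide, CC(=O)N(C)OC
Why: Directed ortho-metalation takes place at C3 of 5, the one ring position flanked by two coordinating oxygens (OMOM and OBn), and the aryllithium acylates the amide once only because the chelated tetrahedral adduct survives until work-up (Weinreb ketone synthesis).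

Step 5
Reactants: 8 1-[3,6-bis(benzyloxy)-2-(methoxymethoxy)phenyl]ethan-1-one
Product: 9 1-[3,6-bis(benzyloxy)-2-hydroxyphenyl]ethan-1-one
Conditions: conc. HCl (cat.), MeOH/THF, 45 °C
Reagents that add atoms: none
Why: Acid-catalysed acetal exchange with methanol cleaves the MOM ether, which the ortho acetyl group labilises further, whereas benzyl aryl ethers are inert to dilute HCl at this temperature.

Step 6
Reactants: 9 1-[3,6-bis(benzyloxy)-2-hydroxyphenyl]ethan-1-one, 10 hexadecanal
Product: 12 rac-5,8-bis(benzyloxy)-2-pentadecyl-2,3-dihydro-4H-chromen-4-one, via hydroxyaryl enone 11 (not isolated)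
Conditions: pyrrolidine (1 equiv), MeOH, 4 Å molecular sieves, slow addition of 10, 60 °C
Reagents that add atoms: none
Why: Kabbe condensation, in which the pyrrolidine-mediated aldol condensation of the acetyl group with the aldehyde gives enone 11 and its phenol closes the pyranone ring by 6-endo-trig oxa-Michael addition, with no stereocontrol at C2 as intended.

Step 7
Reactants: 12 rac-5,8-bis(benzyloxy)-2-pentadecyl-2,3-dihydro-4H-chromen-4-one
Product: 13 (2R,4S)-5,8-bis(benzyloxy)-2-pentadecyl-3,4-dihydro-2H-chromen-4-ol
Conditions: RuCl(p-cymene)[(S,S)-TsDPEN] (2 mol%), HCO2H (3 equiv), DBU (4 equiv), MeCN/THF, 40 °C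
Reagents that add atoms: none
Why: The 16-electron ruthenium amide takes up formate and loses CO2 to give the divalent ruthenium hydride, which passes hydride to C4 and the ligand N–H proton to the carbonyl oxygen through a six-membered outer-sphere transition state; this is a Noyori-type asymmetric transfer hydrogenation run as a dynamic kinetic resolution with elimination-induced racemisation, a reaction type known for 2-substituted chroman-4-ones. The (S,S) ligand delivers hydride to the face of the aryl ketone that makes C4 S, and the ring takes hydride anti to the pseudo-equatorial pentadecyl chain, so only the (2R) enantiomer of 12 is matched and it should give the cis alcohol. C2 is thus controlled by which enantiomer is reduced: DBU removes a C3 proton of the slow (2S) ketone, O1 leaves as the phenoxide of the ring-opened enone 11 already met in step 6 (E1cB), and that phenoxide adds back to either face of the enone to return both enantiomers of 12. No ring is formed in the net reaction; the only closure is this reversible 6-endo-trig oxa-Michael reclosure of the existing pyranone ring. The step needs a large rate difference between the two ketone enantiomers and racemisation faster than reduction of the (2S) ketone; both are secured by C2 lying β to the C4 carbonyl with O1 as an aryloxide leaving group and by the cis preference of the 2-alkylchromanone, while the benzyl ethers are inert. Once C4 is a carbinol, C3 is no longer acidic and C2 is locked.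

Step 8
Reactants: 13 (2R,4S)-5,8-bis(benzyloxy)-2-pentadecyl-3,4-dihydro-2H-chromen-4-ol
Product: 14 (2R)-5,8-bis(benzyloxy)-2-pentadecyl-2,3-dihydro-4H-chromen-4-one
Conditions: Dess–Martin periodinane, CH2Cl2, 0 °C to rt; aq. Na2S2O3, pH 7 phosphate buffer
Reagents that add atoms: none
Why: Dess–Martin oxidation converts the secondary benzylic carbinol into the ketone with acetic acid as the only acidic by-product, so the C4 centre is erased while the re-formed β-aryloxy ketone never meets a base that could open the O1–C2 bond and racemise C2.

Step 9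
Reactants: 14 (2R)-5,8-bis(benzyloxy)-2-pentadecyl-2,3-dihydro-4H-chromen-4-one
Product: 15 (2R)-5,8-dihydroxy-2-pentadecyl-2,3-dihydro-4H-chromen-4-one
Conditions: H2 (1 atm), 10% Pd/C, EtOAc/THF, rt; filtration and concentration under argon
Reagents that add atoms: none
Why: Hydrogenolysis of the two benzyl aryl ethers over palladium runs under neutral conditions in which the electron-rich, hydrogen-bonded aryl ketone is not reduced and the retro-oxa-Michael pathway stays closed, so the target should be obtained with C2 unchanged.

**Compound list**
1 | 2,5-dihydroxybenzaldehyde | O=Cc1cc(O)ccc1O | starting material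
2 | 2,5-bis(benzyloxy)benzaldehyde | O=Cc1cc(OCc2ccccc2)ccc1OCc1ccccc1 | intermediate
3 | 2,5-bis(benzyloxy)phenyl formate | O=COc1cc(OCc2ccccc2)ccc1OCc1ccccc1 | intermediate
4 | 2,5-bis(benzyloxy)phenol | Oc1cc(OCc2ccccc2)ccc1OCc1ccccc1 | intermediate
5 | 1,4-bis(benzyloxy)-2-(methoxymethoxy)benzene | COCOc1cc(OCc2ccccc2)ccc1OCc1ccccc1 | intermediate
6 | [3,6-bis(benzyloxy)-2-(methoxymethoxy)phenyl]lithium | COCOc1c([Li])c(OCc2ccccc2)ccc1OCc1ccccc1 | intermediate
7 | lithium 1-[3,6-bis(benzyloxy)-2-(methoxymethoxy)phenyl]-1-[methoxy(methyl)amino]ethan-1-olate | COCOc1c(C(C)(O[Li])N(C)OC)c(OCc2ccccc2)ccc1OCc1ccccc1 | intermediate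
8 | 1-[3,6-bis(benzyloxy)-2-(methoxymethoxy)phenyl]ethan-1-one | COCOc1c(C(C)=O)c(OCc2ccccc2)ccc1OCc1ccccc1 | intermediate
9 | 1-[3,6-bis(benzyloxy)-2-hydroxyphenyl]ethan-1-one | CC(=O)c1c(O)c(OCc2ccccc2)ccc1OCc1ccccc1 | intermediate
10 | hexadecanal | CCCCCCCCCCCCCCCC=O | starting material
11 | (E)-1-[3,6-bis(benzyloxy)-2-hydroxyphenyl]octadec-2-en-1-one | CCCCCCCCCCCCCCC/C=C/C(=O)c1c(O)c(OCc2ccccc2)ccc1OCc1ccccc1 | intermediate
12 | rac-5,8-bis(benzyloxy)-2-pentadecyl-2,3-dihydro-4H-chromen-4-one | CCCCCCCCCCCCCCCC1CC(=O)c2c(OCc3ccccc3)ccc(OCc3ccccc3)c2O1 | intermediate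
13 | (2R,4S)-5,8-bis(benzyloxy)-2-pentadecyl-3,4-dihydro-2H-chromen-4-ol (2-alkyl and 4-OH cis) | CCCCCCCCCCCCCCC[C@@H]1C[C@H](O)c2c(OCc3ccccc3)ccc(OCc3ccccc3)c2O1 | intermediate
14 | (2R)-5,8-bis(benzyloxy)-2-pentadecyl-2,3-dihydro-4H-chromen-4-one | CCCCCCCCCCCCCCC[C@@H]1CC(=O)c2c(OCc3ccccc3)ccc(OCc3ccccc3)c2O1 | intermediate
15 | (2R)-5,8-dihydroxy-2-pentadecyl-2,3-dihydro-4H-chromen-4-one | CCCCCCCCCCCCCCC[C@@H]1CC(=O)c2c(O)ccc(O)c2O1 | target

**Step count**
Total steps: 9. Longest linear sequence: 9 steps (1 to 15).

**Steps most likely to fail**

Step 7. Racemisation of the (2S) ketone through enone 11 may not keep pace with its slow reduction, which would erode enantiomeric purity and let the trans alcohol build up; hydride may also be spent on the ring-opened enone. The fallback gives up the dynamic process for a plain kinetic resolution with separate recycling. Setting out from 12, the same catalyst with the HCO2H/Et3N (5:2) mixture and no free base in EtOAc at rt would be stopped near half conversion. The (2R) ketone is reduced to 13, where the fallback comes back to the route, and (2S)-5,8-bis(benzyloxy)-2-pentadecyl-2,3-dihydro-4H-chromen-4-one F1 is left behind. After chromatographic separation it would be racemised to 12 with DBU in MeCN in a separate flask and resubmitted.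

Step 6. Self-condensation of hexadecanal through its own enamine, and slow condensation at the doubly ortho-substituted acetyl group, may keep the ring-forming condensation from going to completion. The fallback separates C2–C3 bond formation from ring closure. Setting out from 8 and 10, the lithium enolate of 8 (LiN(iPr)2, THF, −78 °C; NH4Cl quench) would add to hexadecanal to give 1-[3,6-bis(benzyloxy)-2-(methoxymethoxy)phenyl]-3-hydroxyoctadecan-1-one F2. HCl in MeOH would remove the MOM group to give 1-[3,6-bis(benzyloxy)-2-hydroxyphenyl]-3-hydroxyoctadecan-1-one F3. An intramolecular Mitsunobu etherification (PPh3, DIAD, THF, 0 °C to rt) would then close the O1–C2 bond and come back to the route at 12.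

Step 4. Deprotonation at a benzylic CH2 of the benzyl ethers, followed by [1,2]-Wittig rearrangement, may compete with ring lithiation, and the hindered aryllithium may enolise the amide instead of adding to it. The fallback avoids strong base altogether. Setting out from phenol 4, magnesium-mediated ortho-formylation (MgCl2, Et3N, paraformaldehyde, MeCN, reflux) can only attack the single free ortho position and would give 3,6-bis(benzyloxy)-2-hydroxybenzaldehyde F4. MeMgBr (excess, THF, 0 °C; dilute HCl work-up) would give 3,6-bis(benzyloxy)-2-(1-hydroxyethyl)phenol F5, and oxidation of the benzylic alcohol with MnO2 in CH2Cl2 would come back to the route at 9.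

**Further compounds**
F1 | step 7 | (2S)-5,8-bis(benzyloxy)-2-pentadecyl-2,3-dihydro-4H-chromen-4-one | CCCCCCCCCCCCCCC[C@H]1CC(=O)c2c(OCc3ccccc3)ccc(OCc3ccccc3)c2O1
F2 | step 6 | 1-[3,6-bis(benzyloxy)-2-(methoxymethoxy)phenyl]-3-hydroxyoctadecan-1-one | CCCCCCCCCCCCCCCC(O)CC(=O)c1c(OCOC)c(OCc2ccccc2)ccc1OCc1ccccc1
F3 | step 6 | 1-[3,6-bis(benzyloxy)-2-hydroxyphenyl]-3-hydroxyoctadecan-1-one | CCCCCCCCCCCCCCCC(O)CC(=O)c1c(O)c(OCc2ccccc2)ccc1OCc1ccccc1
F4 | step 4 | 3,6-bis(benzyloxy)-2-hydroxybenzaldehyde | O=Cc1c(O)c(OCc2ccccc2)ccc1OCc1ccccc1
F5 | step 4 | 3,6-bis(benzyloxy)-2-(1-hydroxyethyl)phenol | CC(O)c1c(O)c(OCc2ccccc2)ccc1OCc1ccccc1
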